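## Retrosynthetic overview

1. Target 27 ⇐ asymmetric transfer hydrogenation of macrocyclic aryl ketone 26 (sets the R carbinol last) ⇐ debenzylation of 25 ⇐ Lindlar reduction of cycloalkyne 24.
2. 24 ⇐ ring-closing alkyne metathesis of diyne ketone 23. Rings A and B are bought (3,5-dibromophenol, methyl gallate); the 22-membered ring is the only ring built, and it is built last.
3. 23 ⇐ decarboxylation of β-keto ester 21 ⇐ crossed Claisen condensation of aryl methyl ester 15 with the lithium enolate of tert-butyl dec-8-ynoate 18 (forms C1–C2 and joins the two halves).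
4. 15 ⇐ Negishi coupling of aryl bromide 7 with oct-6-ynylzinc iodide; 7 ⇐ Ullmann diaryl ether coupling of gallate-derived phenol 4 with dibromide 6.
5. Both side chains ⇐ 8-iodooct-2-yne 13 (propynyllithium + 1-bromo-5-chloropentane); 18 ⇐ 13 + tert-butyl acetate.

Assumption: catalysts, ligands, bases and solvents are bought; the single stereocentre of the target is R (OH > aryl > alkyl > H).

## Route

Step 1
Reactants: 1 methyl gallate (methyl 3,4,5-trihydroxybenzoate)
Product: 2 methyl 4-(allyloxy)-3,5-dihydroxybenzoate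
Conditions: allyl bromide (1.05 equiv), KHCO3 (3 equiv), DMF, rt
Reagents that add atoms: allyl bromide, C=CCBr
Why: Williamson etherification in which the weak base ionises only the 4-OH (para to the ester, the most acidic), so one equivalent of allyl bromide alkylates that position selectively.

Step 2
Reactants: 2 methyl 4-(allyloxy)-3,5-dihydroxybenzoate
Product: 3 methyl 4-(allyloxy)-3,5-bis(benzyloxy)benzoate
Conditions: BnBr (2.4 equiv), K2CO3, DMF, 60 °C
Reagents that add atoms: benzyl bromide, BrCc1ccccc1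
Why: Williamson etherification of the two remaining phenols; the allyl ether and the methyl ester are inert to K2CO3/DMF.

Step 3
Reactants: 3 methyl 4-(allyloxy)-3,5-bis(benzyloxy)benzoate
Product: 4 methyl 3,5-bis(benzyloxy)-4-hydroxybenzoate
Conditions: Pd(PPh3)4 (2 mol%), morpholine (5 equiv), THF, rt
Reagents that add atoms: none
Why: Tsuji–Trost deallylation, in which zerovalent palladium ionises only the allyl aryl ether and morpholine traps the π-allyl fragment, leaving benzyl ethers and ester untouched.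

Step 4
Reactants: 5 3,5-dibromophenol
Product: 6 1-(benzyloxy)-3,5-dibromobenzene
Conditions: BnBr (1.1 equiv), K2CO3, acetone, reflux
Reagents that add atoms: benzyl bromide, BrCc1ccccc1
Why: Williamson etherification of an unhindered phenol.

Step 5
Reactants: 4 methyl 3,5-bis(benzyloxy)-4-hydroxybenzoate; 6 1-(benzyloxy)-3,5-dibromobenzene (3 equiv)
Product: 7 methyl 3,5-bis(benzyloxy)-4-[3-(benzyloxy)-5-bromophenoxy]benzoate
Conditions: CuI (10 mol%), picolinic acid (20 mol%), K3PO4 (2 equiv), DMSO, 100 °C, Ar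
Reagents that add atoms: none
Why: Ullmann diaryl ether synthesis with a picolinate-ligated copper catalyst suited to di-ortho-substituted phenols; the three-fold excess of the symmetric dibromide holds the reaction at mono-substitution and leaves one bromide as a handle.

Step 6
Reactants: 8 1-bromoprop-1-ene (E/Z mixture); 9 1-bromo-5-chloropentane
Product: 12 8-chlorooct-2-yne, via propyne 10 (not isolated), via 1-propynyllithium 11 (not isolated)
Conditions: 8 (1.5 equiv), n-BuLi (2.2 equiv), THF, −78 °C; then 9 (1.0 equiv), DMPU, −78 °C → rt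
Reagents that add atoms: none
Why: n-BuLi dehydrobrominates 8 to propyne and deprotonates it, and the lithium acetylide then undergoes SN2 alkylation at the C–Br end only, bromide being the far better leaving group.

Step 7
Reactants: 12 8-chlorooct-2-yne
Product: 13 8-iodooct-2-yne
Conditions: NaI (3 equiv), acetone, reflux
Reagents that add atoms: sodium iodide, [Na+].[I-]
Why: Finkelstein halide exchange, driven by precipitation of NaCl from acetone.

Step 8
Reactants: 13 8-iodooct-2-yne; 7 methyl 3,5-bis(benzyloxy)-4-[3-(benzyloxy)-5-bromophenoxy]benzoate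
Product: 15 methyl 3,5-bis(benzyloxy)-4-[3-(benzyloxy)-5-(oct-6-yn-1-yl)phenoxy]benzoate, via (oct-6-yn-1-yl)zinc iodide 14 (not isolated)
Conditions: 13 (1.5 equiv), Zn dust (activated with BrCH2CH2Br and Me3SiCl), LiCl, THF, 40 °C; then 7 (1.0 equiv), Pd(OAc)2 (2 mol%), SPhos (2-dicyclohexylphosphino-2',6'-dimethoxybiphenyl, 4 mol%), THF, rt → 50 °C
Reagents that add atoms: none
Why: Negishi cross-coupling, in which LiCl-assisted zinc insertion into the primary C–I bond gives an alkylzinc that tolerates ester and internal alkyne, and Pd/SPhos couples it with the aryl bromide faster than β-hydride elimination.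

Step 9
Reactants: 16 tert-butyl acetate; 13 8-iodooct-2-yne
Product: 18 tert-butyl dec-8-ynoate, via lithium enolate of tert-butyl acetate 17 (not isolated)
Conditions: LiN(iPr)2 (1.1 equiv), 16 (1.2 equiv), THF, −78 °C; then 13 (1.0 equiv), DMPU, −78 °C → rt
Reagents that add atoms: none
Why: SN2 alkylation of a tert-butyl ester lithium enolate, which does not self-condense, by a primary iodide.

Step 10
Reactants: 18 tert-butyl dec-8-ynoate; 15 methyl 3,5-bis(benzyloxy)-4-[3-(benzyloxy)-5-(oct-6-yn-1-yl)phenoxy]benzoate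
Product: 21 tert-butyl 2-{3,5-bis(benzyloxy)-4-[3-(benzyloxy)-5-(oct-6-yn-1-yl)phenoxy]benzoyl}dec-8-ynoate (racemic at C2), via lithium enolate of tert-butyl dec-8-ynoate 19 (not isolated), via lithium enolate of the β-keto ester 20 (not isolated)
Conditions: 18 (2.5 equiv), LiN(iPr)2 (2.4 equiv), THF, −78 °C; then 15 (1.0 equiv), −78 °C → rt; AcOH
Reagents that add atoms: none
Why: Crossed Claisen condensation in which the non-enolisable aryl methyl ester can only be the acceptor, the tert-butyl ester enolate is stable on warming, and deprotonation of the product to enolate 20 drives the reaction (hence more than 2 equiv of enolate); the new C2 centre is racemic and is erased in step 11.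

Step 11
Reactants: 21 tert-butyl 2-{3,5-bis(benzyloxy)-4-[3-(benzyloxy)-5-(oct-6-yn-1-yl)phenoxy]benzoyl}dec-8-ynoate
Product: 23 1-{3,5-bis(benzyloxy)-4-[3-(benzyloxy)-5-(oct-6-yn-1-yl)phenoxy]phenyl}dec-8-yn-1-one, via β-keto acid 22 (not isolated)
Conditions: TFA/CH2Cl2 (1:4), 0 °C → rt; evaporate; toluene, 90 °C
Reagents that add atoms: none
Why: Acidolysis of the tert-butyl ester (E1 loss of isobutene) followed by thermal decarboxylation of the β-keto acid through the cyclic six-membered transition state; aryl benzyl ethers and internal alkynes tolerate brief dilute TFA.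

Step 12
Reactants: 23 1-{3,5-bis(benzyloxy)-4-[3-(benzyloxy)-5-(oct-6-yn-1-yl)phenoxy]phenyl}dec-8-yn-1-one
Product: 24 tris-O-benzyl macrocyclic ynone (22-membered ring)
Conditions: Mo(≡C-C6H4-4-OMe)(OSiPh3)3 (10 mol%), 5 Å MS, toluene (2 mM), 80 °C
Reagents that add atoms: none
Why: Ring-closing alkyne metathesis of two methyl-capped alkynes, driven by high dilution and trapping of but-2-yne in the sieves; the silanolate-ligated molybdenum alkylidyne tolerates the aryl ketone, the ethers and the strain-free 22-membered ring.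

Step 13
Reactants: 24 tris-O-benzyl macrocyclic ynone (22-membered ring)
Product: 25 tris-O-benzyl (Z)-macrocyclic ketone
Conditions: H2 (1 atm), Pd/CaCO3 poisoned with Pb(OAc)2 (Lindlar catalyst), quinoline, EtOAc, rt
Reagents that add atoms: none
Why: Lindlar semi-hydrogenation delivers both hydrogens syn on the poisoned palladium surface to give only the Z alkene, and neither benzyl ethers nor the aryl ketone are reduced on this catalyst.

Step 14
Reactants: 25 tris-O-benzyl (Z)-macrocyclic ketone
Product: 26 (Z)-macrocyclic triphenol ketone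
Conditions: BCl3 (6 equiv), C6HMe5 (10 equiv), CH2Cl2, −78 °C; then H2O
Reagents that add atoms: none
Why: Lewis-acid debenzylation with pentamethylbenzene as benzyl-cation scavenger cleaves aryl benzyl ethers at −78 °C without touching the isolated Z alkene, ketone or diaryl ether, and it is run before the acid-labile benzylic alcohol exists.

Step 15
Reactants: 26 (Z)-macrocyclic triphenol ketone
Product: 27 target CNP0316989.2 ((R)-carbinol of the (Z)-macrocycle)
Conditions: RuCl[(R,R)-TsDPEN](p-cymene) (2 mol%), HCO2H/Et3N (5:2), DMF, 40 °C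
Reagents that add atoms: none
Why: Noyori–Ikariya asymmetric transfer hydrogenation, in which the (R,R)-TsDPEN divalent ruthenium hydride reduces the aryl alkyl ketone through the CH/π-controlled outer-sphere transition state to the R alcohol (same sense as acetophenone to (R)-1-phenylethanol) and leaves the isolated alkene and phenols alone.

## Compound list

1 | methyl gallate (methyl 3,4,5-trihydroxybenzoate) | COC(=O)c1cc(O)c(O)c(O)c1 | starting material
2 | methyl 4-(allyloxy)-3,5-dihydroxybenzoate | COC(=O)c1cc(O)c(OCC=C)c(O)c1 | intermediate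
3 | methyl 4-(allyloxy)-3,5-bis(benzyloxy)benzoate | COC(=O)c1cc(OCc2ccccc2)c(OCC=C)c(OCc2ccccc2)c1 | intermediate
4 | methyl 3,5-bis(benzyloxy)-4-hydroxybenzoate | COC(=O)c1cc(OCc2ccccc2)c(O)c(OCc2ccccc2)c1 | intermediate
5 | 3,5-dibromophenol | Oc1cc(Br)cc(Br)c1 | starting material
6 | 1-(benzyloxy)-3,5-dibromobenzene | Brc1cc(Br)cc(OCc2ccccc2)c1 | intermediate
7 | methyl 3,5-bis(benzyloxy)-4-[3-(benzyloxy)-5-bromophenoxy]benzoate | COC(=O)c1cc(OCc2ccccc2)c(Oc2cc(Br)cc(OCc3ccccc3)c2)c(OCc2ccccc2)c1 | intermediate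
8 | 1-bromoprop-1-ene (commercial E/Z mixture) | CC=CBr | starting material
9 | 1-bromo-5-chloropentane | ClCCCCCBr | starting material
10 | propyne | CC#C | intermediate (not isolated)
11 | 1-propynyllithium | CC#C[Li] | intermediate (not isolated)
12 | 8-chlorooct-2-yne | CC#CCCCCCCl | intermediate
13 | 8-iodooct-2-yne | CC#CCCCCCI | intermediate
14 | (oct-6-yn-1-yl)zinc iodide | CC#CCCCCC[Zn]I | intermediate (not isolated)
15 | methyl 3,5-bis(benzyloxy)-4-[3-(benzyloxy)-5-(oct-6-yn-1-yl)phenoxy]benzoate | COC(=O)c1cc(OCc2ccccc2)c(Oc2cc(CCCCCC#CC)cc(OCc3ccccc3)c2)c(OCc2ccccc2)c1 | intermediate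
16 | tert-butyl acetate | CC(=O)OC(C)(C)C | starting material
17 | lithium enolate of tert-butyl acetate | C=C(O[Li])OC(C)(C)C | intermediate (not isolated)
18 | tert-butyl dec-8-ynoate | CC#CCCCCCCC(=O)OC(C)(C)C | intermediate
19 | lithium enolate of tert-butyl dec-8-ynoate (enolate geometry not defined) | CC#CCCCCCC=C(O[Li])OC(C)(C)C | intermediate (not isolated)
20 | lithium enolate of the β-keto ester 21 (enolate geometry not defined) | CC#CCCCCCC(C(=O)OC(C)(C)C)=C(O[Li])c1cc(OCc2ccccc2)c(Oc2cc(CCCCCC#CC)cc(OCc3ccccc3)c2)c(OCc2ccccc2)c1 | intermediate (not isolated)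
21 | tert-butyl 2-{3,5-bis(benzyloxy)-4-[3-(benzyloxy)-5-(oct-6-yn-1-yl)phenoxy]benzoyl}dec-8-ynoate (racemic at C2) | CC#CCCCCCC(C(=O)OC(C)(C)C)C(=O)c1cc(OCc2ccccc2)c(Oc2cc(CCCCCC#CC)cc(OCc3ccccc3)c2)c(OCc2ccccc2)c1 | intermediate
22 | β-keto acid: 2-{3,5-bis(benzyloxy)-4-[3-(benzyloxy)-5-(oct-6-yn-1-yl)phenoxy]benzoyl}dec-8-ynoic acid (racemic) | CC#CCCCCCC(C(O)=O)C(=O)c1cc(OCc2ccccc2)c(Oc2cc(CCCCCC#CC)cc(OCc3ccccc3)c2)c(OCc2ccccc2)c1 | intermediate (not isolated)
23 | 1-{3,5-bis(benzyloxy)-4-[3-(benzyloxy)-5-(oct-6-yn-1-yl)phenoxy]phenyl}dec-8-yn-1-one | CC#CCCCCCCC(=O)c1cc(OCc2ccccc2)c(Oc2cc(CCCCCC#CC)cc(OCc3ccccc3)c2)c(OCc2ccccc2)c1 | intermediate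
24 | tris-O-benzyl macrocyclic ynone (22-membered ring): ring B C=O linked by (CH2)6–C≡C–(CH2)5 to C5 of ring A; ring B carries 3,5-bis(benzyloxy) and the 4-O-aryl ether; ring A carries 3-benzyloxy | O=C1CCCCCCC#CCCCCCc2cc(OCc3ccccc3)cc(c2)Oc2c(OCc3ccccc3)cc1cc2OCc1ccccc1 | intermediate
25 | tris-O-benzyl (Z)-macrocyclic ketone: as 24 with a (Z)-CH=CH in place of C≡C | O=C1CCCCCC/C=C\CCCCCc2cc(OCc3ccccc3)cc(c2)Oc2c(OCc3ccccc3)cc1cc2OCc1ccccc1 | intermediate
26 | (Z)-macrocyclic triphenol ketone: as 25 with three free phenols | O=C1CCCCCC/C=C\CCCCCc2cc(O)cc(c2)Oc2c(O)cc1cc2O | intermediate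
27 | target CNP0316989.2: (R)-benzylic alcohol on ring B (2,6-dihydroxy-4-substituted aryl ether), chain CH(OH)–(CH2)6–(Z)-CH=CH–(CH2)5 to C5 of ring A (3-hydroxyphenyl ether) | O[C@@H]1CCCCCC/C=C\CCCCCc2cc(O)cc(c2)Oc2c(O)cc1cc2O | target

## Step count and risks

Total steps: 15. Longest linear sequence: 11 steps (1, 2, 3, 5, 8, 10, 11, 12, 13, 14, 15 from methyl gallate).

Three steps most likely to fail:

Step 5 (Ullmann coupling of a di-ortho-alkoxy phenol with an aryl bromide). The fallback sets out from dibromide 6 and returns at 7. Mono bromine–lithium exchange (n-BuLi, 1.0 equiv, Et2O, −78 °C) gives [3-(benzyloxy)-5-bromophenyl]lithium F1. Quenching with B(OiPr)3 and mild aqueous hydrolysis gives [3-(benzyloxy)-5-bromophenyl]boronic acid F2. Chan–Lam oxidative coupling of F2 (2.5 equiv) with phenol 4 (Cu(OAc)2, pyridine, 4 Å MS, CH2Cl2, air, rt) then forms the diaryl ether at room temperature through an aryl–copper phenoxide instead of through oxidative addition of a hindered partner. The aryl bromide is untouched, and the product is 7.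

Step 12 (alkyne metathesis macrocyclisation in the presence of the ketone). The fallback sets out from diyne 23 and returns at 25, bypassing 24. Lindlar semi-hydrogenation of both alkynes (H2, Pd/CaCO3 poisoned with Pb(OAc)2, quinoline, EtOAc) gives the (Z,Z)-diene ketone 1-{3,5-bis(benzyloxy)-4-[3-(benzyloxy)-5-((Z)-oct-6-en-1-yl)phenoxy]phenyl}-(Z)-dec-8-en-1-one F3. Stereoretentive ring-closing olefin metathesis with the ruthenium dithiolate carbene Ru(=CH-C6H4-2-OiPr)(SIMes)(S2C6H2Cl2-3,6) (SIMes = 1,3-dimesitylimidazolidin-2-ylidene; THF, 2 mM, 40 °C, static vacuum) expels (Z)-but-2-ene and closes the ring with retention of the Z geometry to give 25.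

Step 15 (transfer hydrogenation of a ketone carrying three free phenols; conversion and ee are the risks). The fallback sets out from 26 and returns at 27. Acetylation (Ac2O, pyridine, DMAP, CH2Cl2) gives the triacetate of ketone 26 F4. Corey–Bakshi–Shibata reduction with catecholborane and (S)-1-methyl-3,3-diphenyltetrahydro-1H,3H-pyrrolo[1,2-c][1,3,2]oxazaborole (toluene, −78 → −40 °C) places hydride on the face that gives the R alcohol (aryl as the large group) without hydroborating the alkene, giving the triacetate (R)-alcohol F5. Methanolysis (K2CO3, MeOH, rt) removes the three aryl acetates under basic conditions that cannot ionise the benzylic alcohol, giving 27.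

## Further compounds

F1 | step 5 | [3-(benzyloxy)-5-bromophenyl]lithium | [Li]c1cc(Br)cc(OCc2ccccc2)c1
F2 | step 5 | [3-(benzyloxy)-5-bromophenyl]boronic acid | OB(O)c1cc(Br)cc(OCc2ccccc2)c1
F3 | step 12 | 1-{3,5-bis(benzyloxy)-4-[3-(benzyloxy)-5-((Z)-oct-6-en-1-yl)phenoxy]phenyl}-(Z)-dec-8-en-1-one | C/C=C\CCCCCCC(=O)c1cc(OCc2ccccc2)c(Oc2cc(CCCCC/C=C\C)cc(OCc3ccccc3)c2)c(OCc2ccccc2)c1
F4 | step 15 | triacetate of ketone 26 | O=C1CCCCCC/C=C\CCCCCc2cc(OC(C)=O)cc(c2)Oc2c(OC(C)=O)cc1cc2OC(C)=O
F5 | step 15 | triacetate (R)-alcohol (tri-O-acetyl 27) | O[C@@H]1CCCCCC/C=C\CCCCCc2cc(OC(C)=O)cc(c2)Oc2c(OC(C)=O)cc1cc2OC(C)=O
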